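**Retrosynthetic overview**
1. The target is unmasked last from bis-indole 8 (acetonide on the diol, TBS on the primary alcohol) by one mild hydrolysis.
2. Key disconnection: the bond between C2 of the tryptophol indole and the methine carbon that carries both indoles. Sulfonyl indole 5 re-ionises to cation 4, and O-TBS-tryptophol 7 captures it in a stereoconvergent SN1 Friedel–Crafts union that joins the halves, fixes the 2,3'-connectivity and sets the methine centre from an epimer mixture.
3. Enabling feature: in the unsubstituted indole ring the N1 lone pair is conjugated through C2=C3 to the exocyclic methine carbon, so a leaving group there ionises to a planar 3-alkylidene-3H-indolium ion. The tryptophol indole has C3 blocked by the hydroxyethyl chain and C2–H free, and the adjacent dioxolane C4 (the later carbinol) steers the face.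
4. Precursor 5 comes from a three-component union of indole, (R)-glyceraldehyde acetonide and p-toluenesulfinic acid. Cation 4 first forms there and is stored as the bench-stable sulfone, whose epimeric sulfonyl centre needs no control.
5. No ring is formed: both indole rings are bought, and the dioxolane and silyl ether are the only temporary groups.

Key step: step 3

Remark: the target is read as (2S,3S), meaning the tryptophol-derived indol-2-yl group and the secondary OH are syn when the chain indol-3-yl–C3–C2–C1 is drawn zigzag. (R)-Glyceraldehyde acetonide is taken as commercial and used freshly distilled. The facial sense in step 3 is a model-based prediction, and the first fallback is built to give the same product if the opposite sense prevails.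

**Step 1**
Reactants: 1 indole; 2 (R)-2,2-dimethyl-1,3-dioxolane-4-carbaldehyde
Product: 5 3-{[(4R)-2,2-dimethyl-1,3-dioxolan-4-yl](4-methylbenzenesulfonyl)methyl}-1H-indole (both epimers at the sulfonyl-bearing carbon), via indol-3-yl carbinol 3 (not isolated), via alkylideneindolium cation 4 (not isolated)
Conditions: TolSO2H (1.3 equiv), p-TsOH (10 mol %), MgSO4, EtOAc, 0 °C → rt
Reagents that add atoms: p-toluenesulfinic acid, Cc1ccc(cc1)S(O)=O
Why: Three-component sulfonyl-indole synthesis (Friedel–Crafts hydroxyalkylation of indole C3, ionisation of carbinol 3 to cation 4, capture at carbon by sulfinate faster than by a second indole); the dioxolane centre is not touched, and the sulfonyl-bearing centre forms as an epimer mixture that step 3 erases.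

**Step 2**
Reactants: 6 tryptophol (2-(1H-indol-3-yl)ethanol)
Product: 7 3-[2-(tert-butyldimethylsilyloxy)ethyl]-1H-indole
Conditions: TBSCl (1.1 equiv), imidazole (2 equiv), DMF, 0 °C → rt
Reagents that add atoms: tert-butyldimethylsilyl chloride, CC(C)(C)[Si](C)(C)Cl
Why: Standard imidazole-mediated O-silylation, in which the primary OH reacts far faster than the indole N–H; the silyl ether later prevents O-alkylation and furo[2,3-b]indoline trapping in step 3.

**Step 3**
Reactants: 5 sulfonyl indole (epimer mixture); 7 O-TBS-tryptophol
Product: 8 3-[2-(tert-butyldimethylsilyloxy)ethyl]-2-{(S)-[(4S)-2,2-dimethyl-1,3-dioxolan-4-yl](1H-indol-3-yl)methyl}-1H-indole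
Conditions: InBr3 (10 mol %), 4 Å MS, CH2Cl2, −40 → 0 °C; 7 (2 equiv), slow addition of 5
Reagents that add atoms: none
Why: InBr3 removes the sulfinate from either epimer of 5, pushed out by the N1 lone pair through C2=C3, so both epimers collapse reversibly to the one planar 3-alkylidene-3H-indolium ion 4 already met in step 1 (stereoconvergent SN1), which is now captured by C2 of 7 (C3 is blocked, and any C3 adduct reverts or undergoes a Plancher-type 1,2-shift to C2) and rearomatises. The closest known reaction type is the Lewis-acid-promoted Friedel–Crafts alkylation of indoles with 3-(1-sulfonylalkyl)indoles or 3-indolylmethanols to unsymmetrical bis(indolyl)methanes, including C2-alkylation of 3-substituted indoles. No ring is closed. The new methine centre is controlled by the dioxolane C4 centre: A1,3 strain with the indolium ring (C2–H, or C4–H in the other alkylidene geometry) holds the C4–H bond in the cation plane, so the ring oxygen lies on one face and C5H2 on the other, and the arene should enter anti to the larger, hyperconjugating C4–C5 bond, over the smaller ring oxygen, where its N–H can hydrogen-bond to that oxygen and the developing arenium charge is stabilised; this gives the (S) methine. The step needs C2- over N1-selectivity and mono-alkylation, which the blocked C3 and silylated hydroxyl of 7, the excess of 7 with slow addition of 5, and the low temperature should secure; the in-plane C4–H is orthogonal to the cation π system, which should protect the C4 centre from E1 loss.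

**Step 4**
Reactants: 8 protected bis-indole
Product: 9 colletotryptin B, (2S,3S)-3-[3-(2-hydroxyethyl)-1H-indol-2-yl]-3-(1H-indol-3-yl)propane-1,2-diol
Conditions: AcOH/THF/H2O (3:1:1), 40 °C
Reagents that add atoms: none
Why: Acid-catalysed hydrolysis of the terminal isopropylidene acetal and the primary TBS ether in one operation; aqueous acetic acid is too weak to C3-protonate the indoles and ionise the bis(indolyl)methine, so both stereocentres should be retained.

**Compound list**
1 | indole | c1ccc2[nH]ccc2c1 | starting material
2 | (R)-2,2-dimethyl-1,3-dioxolane-4-carbaldehyde | CC1(C)OC[C@@H](O1)C=O | starting material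
3 | (1H-indol-3-yl)[(4R)-2,2-dimethyl-1,3-dioxolan-4-yl]methanol, both carbinol epimers, not isolated | CC1(C)OC[C@@H](O1)C(O)c1c[nH]c2ccccc12 | intermediate
4 | (Z)-3-{[(4S)-2,2-dimethyl-1,3-dioxolan-4-yl]methylidene}-3H-indol-1-ium, not isolated; formed in step 1 and released again from 5 during step 3 | CC1(C)OC[C@@H](O1)/C=C3\C=[NH+]c2ccccc23 | intermediate
5 | 3-{[(4R)-2,2-dimethyl-1,3-dioxolan-4-yl](4-methylbenzenesulfonyl)methyl}-1H-indole, both epimers at the sulfonyl carbon | CC1(C)OC[C@@H](O1)C(c1c[nH]c2ccccc12)S(=O)(=O)c1ccc(C)cc1 | intermediate
6 | tryptophol | OCCc1c[nH]c2ccccc12 | starting material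
7 | 3-[2-(tert-butyldimethylsilyloxy)ethyl]-1H-indole | CC(C)(C)[Si](C)(C)OCCc1c[nH]c2ccccc12 | intermediate
8 | 3-[2-(tert-butyldimethylsilyloxy)ethyl]-2-{(S)-[(4S)-2,2-dimethyl-1,3-dioxolan-4-yl](1H-indol-3-yl)methyl}-1H-indole | CC(C)(C)[Si](C)(C)OCCc1c([C@H](c2c[nH]c3ccccc23)[C@H]4COC(C)(C)O4)[nH]c5ccccc15 | intermediate
9 | colletotryptin B | OCCc1c([C@H](c2c[nH]c3ccccc23)[C@H](O)CO)[nH]c2ccccc12 | target

**Totals**
Total step count: 4. Longest linear sequence: 3 steps (step 1 → step 3 → step 4, or step 2 → step 3 → step 4).

**Steps most likely to fail, with fallbacks**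

Step 3. The risk is poor or reversed facial selectivity at cation 4 (entry anti to the C4–O bond instead of anti to C4–C5), together with over-alkylation of the product at the free C2 of its indol-3-yl unit. The fallback interchanges the roles of the two indoles: with the same intrinsic facial bias, introducing the aryl groups in the reverse order gives the opposite methine configuration, and the electrophile half then has no free nucleophilic indole position. It sets out from 7 and 2. Compound 7 is N-lithiated (n-BuLi, THF, −78 °C), carboxylated with CO2 and lithiated at C2 with t-BuLi to give the dilithio N-carboxylate F1 (not isolated). Addition of aldehyde 2 and aqueous NH4Cl work-up, in which the carbamic acid loses CO2, should give the indol-2-yl carbinol F2 as an epimer mixture. F2 and indole 1 (excess) with catalytic diphenyl phosphate in CH2Cl2 at −40 → 0 °C should ionise to the indol-2-ylmethyl cation F3 (not isolated), which indole C3 captures. The fallback comes back to the route at 8.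

Step 1. The risk is capture of cation 4 by a second indole (symmetrical bis(indolyl)methane), acid-induced loss of the acetonide, or α-epimerisation of aldehyde 2 before it is consumed. The fallback forms the C–C bond without acid and sets out from 1 and 2. Indole 1 is deprotonated with EtMgBr (Et2O/CH2Cl2, 0 °C) to indol-1-ylmagnesium bromide F4, which should add through C3 to aldehyde 2 at −78 °C. Buffered work-up (NH4Cl/NH3, pH 8) should give carbinol 3, which is treated at once with p-toluenesulfinic acid (1.1 equiv, MgSO4, CH2Cl2, 0 °C). The fallback comes back to the route at 5.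

Step 4. The risk is acid-induced ionisation of the bis(indolyl)methine (retro-Friedel–Crafts with indole exchange or epimerisation at the methine) before hydrolysis is complete. The fallback switches off both indoles during the acid stage and sets out from 8. Boc2O (2.5 equiv) and DMAP (cat.) in MeCN should give the N,N'-di-Boc derivative F5, whose carbamoylated indoles can no longer be C3-protonated or act as leaving groups. Hydrolysis in 80 % aqueous AcOH at 40 °C should then remove the acetonide and the TBS ether to give the di-Boc triol F6. K2CO3 in MeOH at rt should cleave both indole N-Boc groups. The fallback comes back to the route at 9.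

**Further compounds**
F1 | step 3 | lithium 3-[2-(tert-butyldimethylsilyloxy)ethyl]-2-lithioindole-1-carboxylate (not isolated) | CC(C)(C)[Si](C)(C)OCCc1c([Li])n(C(=O)O[Li])c2ccccc12
F2 | step 3 | {3-[2-(tert-butyldimethylsilyloxy)ethyl]-1H-indol-2-yl}[(4R)-2,2-dimethyl-1,3-dioxolan-4-yl]methanol, both carbinol epimers | CC(C)(C)[Si](C)(C)OCCc1c(C(O)[C@H]2COC(C)(C)O2)[nH]c3ccccc13
F3 | step 3 | {3-[2-(tert-butyldimethylsilyloxy)ethyl]-1H-indol-2-yl}[(4S)-2,2-dimethyl-1,3-dioxolan-4-yl]methylium (not isolated) | CC(C)(C)[Si](C)(C)OCCc1c([CH+][C@H]2COC(C)(C)O2)[nH]c3ccccc13
F4 | step 1 | indol-1-ylmagnesium bromide (not isolated) | Br[Mg]n1ccc2ccccc12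
F5 | step 4 | tert-butyl 3-[2-(tert-butyldimethylsilyloxy)ethyl]-2-{(S)-[1-(tert-butoxycarbonyl)indol-3-yl][(4S)-2,2-dimethyl-1,3-dioxolan-4-yl]methyl}indole-1-carboxylate | CC(C)(C)[Si](C)(C)OCCc1c([C@H](c2cn(C(=O)OC(C)(C)C)c3ccccc23)[C@H]4COC(C)(C)O4)n(C(=O)OC(C)(C)C)c5ccccc15
F6 | step 4 | tert-butyl 2-{(1S,2S)-1-[1-(tert-butoxycarbonyl)indol-3-yl]-2,3-dihydroxypropyl}-3-(2-hydroxyethyl)indole-1-carboxylate | OCCc1c([C@H](c2cn(C(=O)OC(C)(C)C)c3ccccc23)[C@H](O)CO)n(C(=O)OC(C)(C)C)c4ccccc14
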